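**Plan**
- The retrosynthesis cuts O1–C2 of ring C of target 15 in an isomerisation sense. The acyl-bearing carbon C4a has an oxygen on both ortho carbons of ring A (C5 and C8a), so ring C can close on either one, and 15 is traced to its 5,8-dihydroxy-7-methoxy isomer 13.
- 13 is cut at C8–O (para-hydroxylation of 5-hydroxyflavone 10) and at the benzyl ether. 10 is cut at O1–C2 and at the C2–C3 bond (chalcone from ketone 7 and aldehyde 6). 6 is cut at its formyl C–C bond and at the aryl C–O bond that goes back to aldehyde 1.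
- Forward: the ring B aldehyde is made (steps 1–3) and joined to the ring A ketone (step 4). Ring C is closed (step 5), the 8-hydroxyl is installed (step 6) and the benzyl group is removed (step 7). Ring C is then opened and reclosed on the other oxygen (step 8).
- Stereochemistry: the target has no stereocentre. The E chalcone geometry and the racemic flavanone centre are both erased when ring C becomes a pyranone.

Key step: step 8

Remark: the target carries three methyl ethers (O7, O2', O5') and three free hydroxyls (5, 6, 4'); compounds 1 and 7 are taken as purchasable.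

**Step 1**
Reactants: 1 2,5-dimethoxybenzaldehyde
Product: 3 2,5-dimethoxyphenol, via 2,5-dimethoxyphenyl formate 2 (not isolated)
Conditions: mCPBA, CH2Cl2, 0 °C → rt; then K2CO3 (cat.), MeOH, rt
Reagents that add atoms: meta-chloroperoxybenzoic acid (mCPBA), O=C(OO)c1cccc(Cl)c1
Why: Baeyer–Villiger oxidation of an electron-rich benzaldehyde, in which the 2-methoxyaryl group migrates in preference to hydride to give the aryl formate, followed by base-catalysed methanolysis of this labile ester to the phenol.

**Step 2**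
Reactants: 3 2,5-dimethoxyphenol
Product: 4 2-(benzyloxy)-1,4-dimethoxybenzene
Conditions: BnBr, K2CO3, acetone, reflux
Reagents that add atoms: benzyl bromide, BrCc1ccccc1
Why: Williamson ether synthesis, the phenoxide displacing bromide in an SN2 reaction to install a protecting group that should survive formylation, aldol, iodine and alkaline persulfate conditions and is removed later by hydrogenolysis.

**Step 3**
Reactants: 4 2-(benzyloxy)-1,4-dimethoxybenzene
Product: 6 4-(benzyloxy)-2,5-dimethoxybenzaldehyde, via iminium salt 5 (not isolated)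
Conditions: POCl3, DMF, 0 → 70 °C; then ice–H2O
Reagents that add atoms: N,N-dimethylformamide, CN(C)C=O; water, O
Why: Vilsmeier–Haack formylation, the chloroiminium electrophile attacking the ring carbon para to the benzyloxy group and ortho to a methoxy group (the most activated and least hindered site, the same orientation as in the formylation of 1,2,4-trimethoxybenzene), after which water hydrolyses iminium salt 5 to the aldehyde.

**Step 4**
Reactants: 6 4-(benzyloxy)-2,5-dimethoxybenzaldehyde; 7 1-(2,6-dihydroxy-4-methoxyphenyl)ethanone (2',6'-dihydroxy-4'-methoxyacetophenone)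
Product: 8 (2E)-3-[4-(benzyloxy)-2,5-dimethoxyphenyl]-1-(2,6-dihydroxy-4-methoxyphenyl)prop-2-en-1-one
Conditions: KOH (50% aq.), EtOH, rt, Ar; then dil. HCl to pH 4
Reagents that add atoms: none
Why: Claisen–Schmidt condensation, the methyl ketone enolate adding to the non-enolisable aldehyde and E1cB loss of water giving the thermodynamically preferred E enone; any flavanone 9 formed on acidification is the intermediate of the next step and is carried along.

**Step 5**
Reactants: 8 (2E)-3-[4-(benzyloxy)-2,5-dimethoxyphenyl]-1-(2,6-dihydroxy-4-methoxyphenyl)prop-2-en-1-one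
Product: 10 2-[4-(benzyloxy)-2,5-dimethoxyphenyl]-5-hydroxy-7-methoxy-4H-chromen-4-one, via flavanone 9 (not isolated)
Conditions: I2 (10 mol%), DMSO, 120 °C
Reagents that add atoms: none
Why: Iodine–DMSO oxidative cyclisation of a 2'-hydroxychalcone, in which 6-endo-trig oxa-Michael addition of one of the two equivalent phenols gives flavanone 9 and iodine then dehydrogenates C2–C3 while DMSO reoxidises the hydrogen iodide, the second phenol remaining as the chelated 5-hydroxyl.

**Step 6**
Reactants: 10 2-[4-(benzyloxy)-2,5-dimethoxyphenyl]-5-hydroxy-7-methoxy-4H-chromen-4-one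
Product: 12 2-[4-(benzyloxy)-2,5-dimethoxyphenyl]-5,8-dihydroxy-7-methoxy-4H-chromen-4-one, via potassium aryl sulfate 11 (not isolated)
Conditions: K2S2O8, aq. KOH, pyridine, 15–20 °C; then HCl (2 M), Na2SO3 (cat.), 90 °C
Reagents that add atoms: potassium persulfate, [K+].[K+].[O-]S(=O)(=O)OOS(=O)(=O)[O-]
Why: Elbs persulfate oxidation, the 5-phenoxide attacking a peroxide oxygen of persulfate through its para carbon C8 to give aryl sulfate 11, which acid hydrolyses to the hydroquinone, ring B being inert because its phenol is benzylated.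

**Step 7**
Reactants: 12 2-[4-(benzyloxy)-2,5-dimethoxyphenyl]-5,8-dihydroxy-7-methoxy-4H-chromen-4-one
Product: 13 5,8-dihydroxy-2-(4-hydroxy-2,5-dimethoxyphenyl)-7-methoxy-4H-chromen-4-one
Conditions: H2 (1 atm), Pd/C (10%), EtOAc–MeOH, rt; product handled under Ar
Reagents that add atoms: none
Why: Catalytic hydrogenolysis of the aryl benzyl ether over palladium on carbon, under mild conditions that should leave the pyranone double bond and the three methyl ethers untouched.

**Step 8**
Reactants: 13 5,8-dihydroxy-2-(4-hydroxy-2,5-dimethoxyphenyl)-7-methoxy-4H-chromen-4-one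
Product: 15 5,6-dihydroxy-2-(4-hydroxy-2,5-dimethoxyphenyl)-7-methoxy-4H-chromen-4-one (CNP0310413.0), via ring-opened 1,3-diketone 14 (not isolated)
Conditions: H2SO4 (2 M), AcOH–H2O (degassed), 100 °C, Ar
Reagents that add atoms: none
Why: Wessely–Moser rearrangement: protonation of the C4 carbonyl activates C2 of ring C, water adds there and the O1–C2 bond breaks, giving diketone 14 in which the acyl-bearing carbon (the former C4a) has a free hydroxyl on each ortho carbon. After rotation about the aryl–carbonyl bond the hydroxyl that was at C5 attacks the ring B side ketone (6-exo-trig hemiketal formation) and loss of water closes the new six-membered pyranone through a new O1–C2 bond, so that the former 8-hydroxyl becomes the 6-hydroxyl. The closest known reactions are the acid isomerisation of 5,8- and 5,7,8-oxygenated flavones to the 5,6- and 5,6,7-series and the interconversion of 8- and 6-substituted 5,7-dihydroxyflavones in hot dilute mineral acid, the latter leaving ethers untouched. No stereocentre is formed. The selectivity needed is the direction of reclosure, which is under thermodynamic control: 15 should be favoured, as in the classical cases, because its 6-OH, 5-OH and C4=O form one continuous hydrogen-bond chain, whereas the 8-OH of 13 has only O1 and the 7-methoxy oxygen as neighbours. Dilute non-nucleophilic acid and exclusion of air should keep the three methyl ethers and the oxidisable hydroquinone and catechol units intact, and unchanged 13 is separated by chromatography and resubmitted.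

**Compound list**
1 | 2,5-dimethoxybenzaldehyde | COc1ccc(OC)c(C=O)c1 | starting material
2 | 2,5-dimethoxyphenyl formate | COc1ccc(OC)c(OC=O)c1 | intermediate
3 | 2,5-dimethoxyphenol | COc1ccc(OC)c(O)c1 | intermediate
4 | 2-(benzyloxy)-1,4-dimethoxybenzene | COc1ccc(OC)c(OCc2ccccc2)c1 | intermediate
5 | N-{[4-(benzyloxy)-2,5-dimethoxyphenyl]methylidene}-N-methylmethanaminium dichlorophosphate | COc1cc(OCc2ccccc2)c(OC)cc1C=[N+](C)C.[O-]P(=O)(Cl)Cl | intermediate
6 | 4-(benzyloxy)-2,5-dimethoxybenzaldehyde | COc1cc(OCc2ccccc2)c(OC)cc1C=O | intermediate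
7 | 1-(2,6-dihydroxy-4-methoxyphenyl)ethanone | COc1cc(O)c(C(C)=O)c(O)c1 | starting material
8 | (2E)-3-[4-(benzyloxy)-2,5-dimethoxyphenyl]-1-(2,6-dihydroxy-4-methoxyphenyl)prop-2-en-1-one | COc1cc(O)c(C(=O)/C=C/c2cc(OC)c(OCc3ccccc3)cc2OC)c(O)c1 | intermediate
9 | (±)-2-[4-(benzyloxy)-2,5-dimethoxyphenyl]-5-hydroxy-7-methoxy-2,3-dihydro-4H-chromen-4-one (racemic) | COc1cc(O)c2C(=O)CC(c3cc(OC)c(OCc4ccccc4)cc3OC)Oc2c1 | intermediate
10 | 2-[4-(benzyloxy)-2,5-dimethoxyphenyl]-5-hydroxy-7-methoxy-4H-chromen-4-one | COc1cc(-c2cc(=O)c3c(O)cc(OC)cc3o2)c(OC)cc1OCc1ccccc1 | intermediate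
11 | potassium 2-[4-(benzyloxy)-2,5-dimethoxyphenyl]-5-hydroxy-7-methoxy-4-oxo-4H-chromen-8-yl sulfate | COc1cc(-c2cc(=O)c3c(O)cc(OC)c(OS(=O)(=O)[O-])c3o2)c(OC)cc1OCc1ccccc1.[K+] | intermediate
12 | 2-[4-(benzyloxy)-2,5-dimethoxyphenyl]-5,8-dihydroxy-7-methoxy-4H-chromen-4-one | COc1cc(-c2cc(=O)c3c(O)cc(OC)c(O)c3o2)c(OC)cc1OCc1ccccc1 | intermediate
13 | 5,8-dihydroxy-2-(4-hydroxy-2,5-dimethoxyphenyl)-7-methoxy-4H-chromen-4-one | COc1cc(-c2cc(=O)c3c(O)cc(OC)c(O)c3o2)c(OC)cc1O | intermediate
14 | 1-(4-hydroxy-2,5-dimethoxyphenyl)-3-(2,3,6-trihydroxy-4-methoxyphenyl)propane-1,3-dione | COc1cc(C(=O)CC(=O)c2c(O)cc(OC)c(O)c2O)c(OC)cc1O | intermediate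
15 | 5,6-dihydroxy-2-(4-hydroxy-2,5-dimethoxyphenyl)-7-methoxy-4H-chromen-4-one (CNP0310413.0) | COc1cc(-c2cc(=O)c3c(O)c(O)c(OC)cc3o2)c(OC)cc1O | target

**Totals**
Total step count: 8. Longest linear sequence: 8 steps (1 → 15); ketone 7 enters at step 4.

**Steps most likely to fail**

1. Step 8. The pyranone may open too slowly in dilute acid, the opening–reclosure equilibrium may stall at a mixture, the diketone may undergo retro-Claisen cleavage, or the hydroquinone may be oxidised by traces of air. The fallback builds ring A with the closure direction fixed by protecting groups; it sets out from 7 and 6 and comes back at 15.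
 - Mono-benzylation of 7 (BnBr, 1 equiv, K2CO3, acetone) should give 1-[2-(benzyloxy)-6-hydroxy-4-methoxyphenyl]ethanone F1.
 - Elbs oxidation of F1 (K2S2O8, aq. KOH; then dil. HCl, heat) para to the remaining chelated hydroxyl passes through potassium 3-acetyl-2-(benzyloxy)-4-hydroxy-6-methoxyphenyl sulfate F2 to 1-[2-(benzyloxy)-3,6-dihydroxy-4-methoxyphenyl]ethanone F3.
 - Benzylation of the new, non-chelated hydroxyl (BnBr, K2CO3, acetone) gives 1-[2,3-bis(benzyloxy)-6-hydroxy-4-methoxyphenyl]ethanone F4.
 - Claisen–Schmidt condensation of F4 with 6 (KOH, EtOH) gives (2E)-1-[2,3-bis(benzyloxy)-6-hydroxy-4-methoxyphenyl]-3-[4-(benzyloxy)-2,5-dimethoxyphenyl]prop-2-en-1-one F5.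
 - Iodine–DMSO cyclisation of F5 passes through (±)-5,6-bis(benzyloxy)-2-[4-(benzyloxy)-2,5-dimethoxyphenyl]-7-methoxy-2,3-dihydro-4H-chromen-4-one F6 to 5,6-bis(benzyloxy)-2-[4-(benzyloxy)-2,5-dimethoxyphenyl]-7-methoxy-4H-chromen-4-one F7. Only one ring A hydroxyl is free, so only the 5,6,7-pattern can form.
 - Hydrogenolysis of F7 (H2, Pd/C) removes the three benzyl groups and gives 15.

2. Step 6. Conversion of the chelated phenoxide may be low, the hydroquinone formed may be over-oxidised by persulfate, or alkaline opening of the pyranone may compete. The fallback sets out from 10 and comes back at 12: Teuber oxidation of 10 with potassium nitrosodisulfonate, ON(SO3K)2 (KH2PO4 buffer, acetone–H2O), should give the para-quinone 2-[4-(benzyloxy)-2,5-dimethoxyphenyl]-7-methoxy-4H-chromene-4,5,8-trione F8. Reduction of F8 with Na2S2O4 (EtOAc–H2O) gives 12.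

3. Step 4. The aldol addition may be slow or incomplete, because the doubly deprotonated ketone enolises reluctantly and the aldehyde is an electron-rich, weak electrophile, and a Cannizzaro reaction may compete. The fallback replaces the aldol by a C-acylation of Baker–Venkataraman type; it sets out from 6 and 7 and comes back at 10.
 - Pinnick oxidation of 6 (NaClO2, NaH2PO4, 2-methyl-2-butene, t-BuOH–H2O) gives 4-(benzyloxy)-2,5-dimethoxybenzoic acid F9.
 - Oxalyl chloride with catalytic DMF converts F9 into 4-(benzyloxy)-2,5-dimethoxybenzoyl chloride F10.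
 - The polyanion of 7, made with LiN(SiMe3)2 (4 equiv, THF, −78 °C → rt), is acylated on carbon by F10 to give 1-[4-(benzyloxy)-2,5-dimethoxyphenyl]-3-(2,6-dihydroxy-4-methoxyphenyl)propane-1,3-dione F11.
 - Cyclodehydration of F11 (AcOH, cat. H2SO4, 90 °C) gives 10.

**Further compounds**
F1 | step 8 | 1-[2-(benzyloxy)-6-hydroxy-4-methoxyphenyl]ethanone | COc1cc(O)c(C(C)=O)c(OCc2ccccc2)c1
F2 | step 8 | potassium 3-acetyl-2-(benzyloxy)-4-hydroxy-6-methoxyphenyl sulfate | COc1cc(O)c(C(C)=O)c(OCc2ccccc2)c1OS(=O)(=O)[O-].[K+]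
F3 | step 8 | 1-[2-(benzyloxy)-3,6-dihydroxy-4-methoxyphenyl]ethanone | COc1cc(O)c(C(C)=O)c(OCc2ccccc2)c1O
F4 | step 8 | 1-[2,3-bis(benzyloxy)-6-hydroxy-4-methoxyphenyl]ethanone | COc1cc(O)c(C(C)=O)c(OCc2ccccc2)c1OCc1ccccc1
F5 | step 8 | (2E)-1-[2,3-bis(benzyloxy)-6-hydroxy-4-methoxyphenyl]-3-[4-(benzyloxy)-2,5-dimethoxyphenyl]prop-2-en-1-one | COc1cc(O)c(C(=O)/C=C/c2cc(OC)c(OCc3ccccc3)cc2OC)c(OCc2ccccc2)c1OCc1ccccc1
F6 | step 8 | (±)-5,6-bis(benzyloxy)-2-[4-(benzyloxy)-2,5-dimethoxyphenyl]-7-methoxy-2,3-dihydro-4H-chromen-4-one (racemic) | COc1cc(C2CC(=O)c3c(OCc4ccccc4)c(OCc4ccccc4)c(OC)cc3O2)c(OC)cc1OCc1ccccc1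
F7 | step 8 | 5,6-bis(benzyloxy)-2-[4-(benzyloxy)-2,5-dimethoxyphenyl]-7-methoxy-4H-chromen-4-one | COc1cc(-c2cc(=O)c3c(OCc4ccccc4)c(OCc4ccccc4)c(OC)cc3o2)c(OC)cc1OCc1ccccc1
F8 | step 6 | 2-[4-(benzyloxy)-2,5-dimethoxyphenyl]-7-methoxy-4H-chromene-4,5,8-trione | COC1=CC(=O)c2c(oc(-c3cc(OC)c(OCc4ccccc4)cc3OC)cc2=O)C1=O
F9 | step 4 | 4-(benzyloxy)-2,5-dimethoxybenzoic acid | COc1cc(OCc2ccccc2)c(OC)cc1C(=O)O
F10 | step 4 | 4-(benzyloxy)-2,5-dimethoxybenzoyl chloride | COc1cc(OCc2ccccc2)c(OC)cc1C(=O)Cl
F11 | step 4 | 1-[4-(benzyloxy)-2,5-dimethoxyphenyl]-3-(2,6-dihydroxy-4-methoxyphenyl)propane-1,3-dione | COc1cc(O)c(C(=O)CC(=O)c2cc(OC)c(OCc3ccccc3)cc2OC)c(O)c1
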